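(The data are simulated with made-up constants.)

The constants of this scheme are hidden from me, so I turn the readings into times, and I carry one of them: from the zeta run, whose target falls from 6.2% at 10.0 min to 2.1% at 25.0 min, I read 13.9 min as the target's lifetime, the mean time a target survives against starting material once it has stopped being made. I treat this as a pseudo-first-order lifetime, since the zeta run has lost just 21.6% of its starting material by 50.0 min.

| setting | zeta | theta | epsilon | Sunday's | Saturday's | Monday's | Wednesday's | Thursday's |
|---|---|---|---|---|---|---|---|---|
| starting material | 10 mM | 10 mM | 10 mM | 10 mM | 10 mM | 10 mM | 10 mM | 10 mM |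
| partner | 11 mM | 11 mM | 11 mM | 11.0 mM | 11.0 mM | 11.0 mM (in portions, 2, over 40 min) | 11.0 mM (fed, over 40 min) | 11.0 mM (fed, over 10 min) |
| second substrate | 2 mM | 2 mM | 2 mM | 2.00 mM | 2.00 mM | 2.00 mM | 2.00 mM | 2.00 mM |
| third substrate | 10 mM | 5 mM | 20 mM | 10.0 mM | 10.0 mM (fed, over 40 min) | 10.0 mM | 10.0 mM | 10.0 mM |
| remark | run made earlier | run made earlier | run made earlier | everything together at the start | all else is in the flask from the start; the feed brings no volume worth counting | first portion at the start, last at 40 min | all else is in the flask from the start; the feed brings no volume worth counting | all else is in the flask from the start; the feed brings no volume worth counting |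
| time |  |  |  | 50 min | 50 min | 50 min | 50 min | 50 min |

| run | time / min | target / % | side product / % |
|---|---|---|---|
| zeta | 3.00 | 7.1 | 2.1 |
| zeta | 10.0 | 6.2 | 9.1 |
| zeta | 20.0 | 3.5 | 16.0 |
| zeta | 25.0 | 2.1 | 17.6 |
| zeta | 40.0 | 0.6 | 20.5 |
| zeta | 50.0 | 0.4 | 21.2 |
| theta | 3.00 | 7.1 | 2.0 |
| theta | 10.0 | 6.4 | 9.6 |
| theta | 20.0 | 3.1 | 16.1 |
| theta | 25.0 | 1.9 | 17.7 |
| theta | 40.0 | 0.9 | 20.1 |
| theta | 50.0 | 0.5 | 21.6 |
| epsilon | 8.00 | 7.0 | 7.5 |
| epsilon | 15.0 | 3.8 | 12.9 |
| epsilon | 25.0 | 1.9 | 17.2 |
| epsilon | 30.0 | 1.6 | 18.3 |
| epsilon | 40.0 | 1.1 | 19.6 |
| epsilon | 50.0 | 0 | 20.8 |

(each reading ± 0.3 percentage points)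

- in percentages every species weighs as the starting material in it: one side product counts as two
- steps under discussion: starting material + partner -> target; second substrate + partner -> second product; third substrate + partner -> third product; starting material + target -> side product; 2 partner -> homo dimer; partner -> decomposed reagent

1. the best flask by share of target in target plus side product; "all alike" if 1.5 percentage points covers them all (Sunday's / Saturday's / Monday's / Wednesday's / Thursday's / all alike)
2. share of target in target plus side product at the end, Sunday's
3. share of target in target plus side product at the end, Saturday's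
4. share of target in target plus side product at the end, Monday's
5. share of target in target plus side product at the end, Wednesday's
6. share of target in target plus side product at the end, Thursday's

Each side product has eaten one target, so target plus half the side product counts the target ever made. At the last readings this sum is 11.0% in the zeta run, 11.3% in the theta run and 10.4% in the epsilon run, with third substrate at 10 mM, 5 mM and 20 mM, so I place Saturday's beside Sunday's. I assume that dosing moves this sum little. The kept fraction of the target is then exp(−delay/lifetime), the delay being the time from its making to the end, and the share is kept/(2 − kept), in which the made amount cancels.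

Two extreme versions of the flask can be reckoned in the head. If the target appears whole at the start, 2.71% is kept over 50 min and the share is 1.37%. If it appears whole at 40 min, 48.6% is kept and the share is 32.1%. I place Sunday's just above the first extreme, as the zeta sum already reads 8.15% at 3.00 min. Taking the making as spread evenly over the feed and averaging the kept fraction gives 2.03% for Thursday's and 8.63% for Wednesday's. Monday's, with one portion at each extreme, keeps 25.6% and gives 14.7%, so I commit to Monday's.

The forecast also names Monday's, with Sunday's 1.9%, Saturday's 1.9%, Monday's 16.3%, Wednesday's 9.5% and Thursday's 2.7%, its last three standing higher than my figures, and it says: “dosing barely changes total target made, only when it is made”.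

The simulation gives Monday's at 17.2%, then Wednesday's 10.6%, Thursday's 2.87%, Saturday's 2.06% and Sunday's 2.00%. At 50.0 min Monday's target is still being made, at 0.171 of the rate at which it is used up, with 0.913% of the partner's charge left. Monday's made amount, target plus half the side product at the end, is 10.9%, and my kept fraction from the 13.9 min lifetime turns it into 2.79% of target, against 3.19% in Monday's flask.

    starting material + partner → target (k = 0.0750 M⁻¹ s⁻¹)
    second substrate + partner → second product (k = 0.250 M⁻¹ s⁻¹)
    third substrate + partner → third product (k = 0.0250 M⁻¹ s⁻¹)
    starting material + target → side product (k = 0.140 M⁻¹ s⁻¹)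
    2 partner → homo dimer (k = 0.0190 M⁻¹ s⁻¹)
    partner → decomposed reagent (k = 0.00540 s⁻¹)

Take Monday's recipe with 17 mM of starting material: taken as inverse to the starting material, the lifetime shortens to 8.15 min, which keeps 14.8% and gives a share of 7.99%. The computed neighbour flask ends with 1.98% of target and 16.5% of side product, in percent of its own starting material, a share of 10.7%.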